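**Retrosynthetic overview**
1. C5–H: the only stereocentre is set last, by enantioselective decarboxylative protonation of a racemic C5-carboxylic acid. Both enantiomers converge through one planar furanolate.
2. Aryl–prenyl bond: late Friedel–Crafts prenylation of the benzylic phenol ring (ring B) of the unprenylated acid, the chemical counterpart of aromatic prenyl transfer.
3. Butenolide C4–C5 and O1–C2 bonds: aldol/lactonization homodimerization of two molecules of 4-hydroxyphenylpyruvic acid, as in the biosynthesis of this lactone family.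
4. Ring order: the butenolide is the only ring made (step 1). Both benzene rings are bought.

Assumption: C5 of the given SMILES is (R) (O1 > C4 > CH2Ar > H). The facial sense of step 3 has no direct precedent, so the quinine-derived thiourea is written, and its quinidine-derived pseudoenantiomer replaces it, all else equal, if chiral HPLC/ECD of the first run shows (S).

**Step 1**
Reactants: 1 4-hydroxyphenylpyruvic acid (two molecules, donor and acceptor)
Product: 3 rac-4-hydroxy-2-(4-hydroxybenzyl)-3-(4-hydroxyphenyl)-5-oxo-2,5-dihydrofuran-2-carboxylic acid, via open-chain aldol diacid 2 (not isolated)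
Conditions: NaOH (1.5 equiv per 1), degassed H2O (1 M), Ar, 0 °C to rt, 18 h; then 6 M HCl to pH 1, rt, 2 h; EtOAc extraction
Reagents that add atoms: none
Why: Base-mediated self-aldol addition of an arylpyruvate enolate to the keto group of a second arylpyruvate (the pyruvate-to-zymonic-acid reaction type, long known for phenylpyruvic acid) is followed by acid-driven γ-lactonization to the conjugated enol lactone; donor and acceptor are the same molecule, so there is no cross-selectivity issue, and C5 is deliberately formed racemic because step 3 erases and resets it.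

**Step 2**
Reactants: 3 rac-4-hydroxy-2-(4-hydroxybenzyl)-3-(4-hydroxyphenyl)-5-oxo-2,5-dihydrofuran-2-carboxylic acid; 4 2-methylbut-3-en-2-ol
Product: 5 rac-4-hydroxy-2-[4-hydroxy-3-(3-methylbut-2-en-1-yl)benzyl]-3-(4-hydroxyphenyl)-5-oxo-2,5-dihydrofuran-2-carboxylic acid
Conditions: 4 (1.0 equiv, slow addition), BF3·OEt2 (30 mol %), 1,4-dioxane, 15–20 °C, 4 h, stopped at about 60 % conversion; C18 chromatography below 30 °C, recovered 3 recycled
Reagents that add atoms: 2-methylbut-3-en-2-ol (4), CC(C)(O)C=C
Why: Friedel–Crafts prenylation by the dimethylallyl cation should favour ring B, because only positions ortho to a phenolic OH are open, ring B is a p-cresol-type arene insulated from the lactone by CH2 while ring A is a less nucleophilic p-coumarate-type (vinylogous acyl) arene, attack at enol carbon C4 would create two adjacent quaternary carbons, O-prenyl by-products re-ionise under BF3, and partial conversion limits chroman formation and diprenylation; no stereocentre is set.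

**Step 3**
Reactants: 5 rac-4-hydroxy-2-[4-hydroxy-3-(3-methylbut-2-en-1-yl)benzyl]-3-(4-hydroxyphenyl)-5-oxo-2,5-dihydrofuran-2-carboxylic acid
Product: 7 (5R)-3-hydroxy-4-(4-hydroxyphenyl)-5-[4-hydroxy-3-(3-methylbut-2-en-1-yl)benzyl]furan-2(5H)-one, via furan-2,3-diol dienolate 6 (not isolated)
Conditions: N-[3,5-bis(trifluoromethyl)phenyl]-N'-[(8α,9S)-6'-methoxycinchonan-9-yl]thiourea (1.0 equiv, recovered by acid/base extraction), degassed THF (0.05 M), Ar, 30 °C, 48–72 h; recrystallization to upgrade ee if needed
Reagents that add atoms: none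
Why: Proposed new method: the quinuclidine deprotonates the C5-CO2H, the ion-paired carboxylate loses CO2 because the resulting C5 carbanion is a vinylogous enolate that is an aromatic 2-oxidofuran (6), the thiourea binds the O2/O3 edge of this planar anion, and the quinuclidinium N–H delivers the proton to the Si face of C5, so both enantiomers of 5 converge on (R)-7, which resists racemization because the amine can only remove its enol O–H and not C5–H; the closest known reaction types are the cinchona-thiourea-mediated enantioselective decarboxylative protonation of malonic hemiesters and the cinchona-catalysed isomerization of β,γ- to α,β-butenolides by enantioselective γ-protonation of the same kind of furanolate.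

**Compound list**
1 | 4-hydroxyphenylpyruvic acid | O=C(O)C(=O)Cc1ccc(O)cc1 | starting material
2 | 2-hydroxy-2-(4-hydroxybenzyl)-3-(4-hydroxyphenyl)-4-oxopentanedioic acid (open-chain aldol, racemic diastereomer mixture, not isolated) | OC(=O)C(=O)C(c1ccc(O)cc1)C(O)(Cc1ccc(O)cc1)C(O)=O | intermediate
3 | rac-4-hydroxy-2-(4-hydroxybenzyl)-3-(4-hydroxyphenyl)-5-oxo-2,5-dihydrofuran-2-carboxylic acid | OC(=O)C1(Cc2ccc(O)cc2)OC(=O)C(O)=C1c1ccc(O)cc1 | intermediate
4 | 2-methylbut-3-en-2-ol | CC(C)(O)C=C | starting material
5 | rac-4-hydroxy-2-[4-hydroxy-3-(3-methylbut-2-en-1-yl)benzyl]-3-(4-hydroxyphenyl)-5-oxo-2,5-dihydrofuran-2-carboxylic acid | CC(C)=CCc1cc(CC2(C(O)=O)OC(=O)C(O)=C2c2ccc(O)cc2)ccc1O | intermediate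
6 | 5-[4-hydroxy-3-(3-methylbut-2-en-1-yl)benzyl]-4-(4-hydroxyphenyl)furan-2,3-diol (present as its mono-anion paired with the protonated catalyst, drawn neutral, achiral, not isolated) | CC(C)=CCc1cc(Cc2oc(O)c(O)c2-c2ccc(O)cc2)ccc1O | intermediate
7 | (5R)-3-hydroxy-4-(4-hydroxyphenyl)-5-[4-hydroxy-3-(3-methylbut-2-en-1-yl)benzyl]furan-2(5H)-one | CC(C)=CCc1cc(C[C@H]2OC(=O)C(O)=C2c2ccc(O)cc2)ccc1O | target

**Totals**
Total step count: 3. Longest linear sequence: 3.

**Steps most likely to fail (most risky first)**

**Step 3.** CO2 loss may need temperatures at which the ion pair is no longer ordered. The free phenol and enol OH groups may also shuttle protons achirally and lower the ee.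
The fallback sets out from 5 and comes back at 7, replacing asymmetric catalysis by resolution with recycling. Compound 5 is decarboxylated thermally in pyridine at 90 °C under Ar (through 6) to racemic 3-hydroxy-4-(4-hydroxyphenyl)-5-[4-hydroxy-3-(3-methylbut-2-en-1-yl)benzyl]furan-2(5H)-one F1. This is separated by preparative SFC on an amylose carbamate chiral phase to give 7. The unwanted (5S)-enantiomer F2 is racemised with catalytic DBU in THF through the same furanolate and re-injected.

**Step 2.** Ring B over ring A selectivity may be modest. Conversion is low by design, and the o-prenylphenol can cyclise to the chroman.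
The fallback sets out from 1 and comes back at 7, bypassing 3 and 5 by installing the prenyl group before the ring is made.
- Tyrosol, 2-(4-hydroxyphenyl)ethanol, is C-prenylated as its sodium phenoxide (NaH 1.0 equiv, prenyl bromide, toluene, rt). There is only one arene, so no ring choice arises. The product is 2-[4-hydroxy-3-(3-methylbut-2-en-1-yl)phenyl]ethanol F3.
- Parikh–Doering oxidation (SO3·pyridine, DMSO, Et3N, 0 °C) gives 4-hydroxy-3-(3-methylbut-2-en-1-yl)phenylacetaldehyde F4.
- Enamine aldol addition of 1 to slowly added F4 follows, with (R)-2-(pyrrolidin-2-yl)-1H-benzimidazole and CF3CO2H (20 mol % each, THF, 0 °C). The D-proline series is chosen by proline-type aldol topicity. The product is (4R)-4-hydroxy-5-[4-hydroxy-3-(3-methylbut-2-en-1-yl)phenyl]-3-(4-hydroxyphenyl)-2-oxopentanoic acid F5, which lactonizes in the flask to 7.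

**Step 1.** The risks are the retro-aldol equilibrium, autoxidation of the electron-rich enolate, and incomplete lactonization of the free diacid.
The fallback sets out from 1 and comes back at 3, moving the dimerization to the ester series, where lactonization is an irreversible transesterification.
- Fischer esterification of 1 (MeOH, catalytic H2SO4, reflux) gives methyl 4-hydroxyphenylpyruvate F6.
- DBU (1.0 equiv, DMF, 0 °C, Ar) gives the open-chain aldol dimethyl ester F7. This closes in the flask to racemic methyl 4-hydroxy-2-(4-hydroxybenzyl)-3-(4-hydroxyphenyl)-5-oxo-2,5-dihydrofuran-2-carboxylate F8.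
- Saponification of the C5 ester (LiOH, THF/H2O, 0 °C, Ar; then HCl to pH 1) gives 3.

**Further compounds**
F1 | step 3 | racemic 3-hydroxy-4-(4-hydroxyphenyl)-5-[4-hydroxy-3-(3-methylbut-2-en-1-yl)benzyl]furan-2(5H)-one | CC(C)=CCc1cc(CC2OC(=O)C(O)=C2c2ccc(O)cc2)ccc1O
F2 | step 3 | (5S)-3-hydroxy-4-(4-hydroxyphenyl)-5-[4-hydroxy-3-(3-methylbut-2-en-1-yl)benzyl]furan-2(5H)-one | CC(C)=CCc1cc(C[C@@H]2OC(=O)C(O)=C2c2ccc(O)cc2)ccc1O
F3 | step 2 | 2-[4-hydroxy-3-(3-methylbut-2-en-1-yl)phenyl]ethanol | CC(C)=CCc1cc(CCO)ccc1O
F4 | step 2 | 4-hydroxy-3-(3-methylbut-2-en-1-yl)phenylacetaldehyde | CC(C)=CCc1cc(CC=O)ccc1O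
F5 | step 2 | (4R)-4-hydroxy-5-[4-hydroxy-3-(3-methylbut-2-en-1-yl)phenyl]-3-(4-hydroxyphenyl)-2-oxopentanoic acid | CC(C)=CCc1cc(C[C@@H](O)C(c2ccc(O)cc2)C(=O)C(O)=O)ccc1O
F6 | step 1 | methyl 4-hydroxyphenylpyruvate | COC(=O)C(=O)Cc1ccc(O)cc1
F7 | step 1 | dimethyl 2-hydroxy-2-(4-hydroxybenzyl)-3-(4-hydroxyphenyl)-4-oxopentanedioate | COC(=O)C(=O)C(c1ccc(O)cc1)C(O)(Cc1ccc(O)cc1)C(=O)OC
F8 | step 1 | racemic methyl 4-hydroxy-2-(4-hydroxybenzyl)-3-(4-hydroxyphenyl)-5-oxo-2,5-dihydrofuran-2-carboxylate | COC(=O)C1(Cc2ccc(O)cc2)OC(=O)C(O)=C1c1ccc(O)cc1
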